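Labdane numbering is used (ring A: C1–C5, C10; ring B: C5–C10; C19 is the CH2OH carbon). Retrosynthetic cuts, in order: C13=C14 (olefination); C1–C10 and C2–C3 of ring A together; C4–C19 (formaldehyde aldol); C9–C11 (Grignard); C10–C20 (Mannich). This leaves (S)-carvone.
Forward: ring B is the carvone ring and is dressed first (C20 methylene, C9 chain, isopropenyl turned into a C(CH3)(CHO)2 group). Ring A is then closed in one operation around acrolein as the C1–C2 unit, and the C14–C15 acid end is joined last.
Enabling feature: in ring A the methyl-bearing quaternary C10 and the carbinol C3 stand 1,4 to each other across an unsubstituted C1–C2 bridge. C10–CH3 can therefore be read as H· added to an exocyclic C10=C20 methylene, C3–O as a formyl group, and C4 (CH3, C3, C19) as a prochiral 2-methylmalondialdehyde carbon.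
Stereochemistry: C5 comes from (S)-carvone and C9 from hydride delivery anti to the C5 substituent. C10, C4, C3 (and the temporary C2) are set in the key step under control of C5 and C9, and the 13E alkene comes from the olefination.
Helpers: the formyl group of acrolein at C2 (taken out by decarbonylation), the aldehyde level at C19 (reduced late), the side-chain ketal and the allyl ester.

Key step: step 8

Assumption: 1, 5, 15 and 21 are taken as commercial, and the sensitive intermediates 4 and 8 are taken to survive being carried on at once without storage.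

Step 1
Reactants: 1 (S)-(+)-carvone
Product: 4 (5R)-2-methyl-6-methylidene-5-(prop-1-en-2-yl)cyclohex-2-en-1-one, via Mannich base 2 (not isolated), via methiodide 3 (not isolated)
Conditions: LiN(i-Pr)2, THF, −78 °C; CH2=NMe2+ I−, −78 → 0 °C; MeI, Et2O, rt; aq. NaHCO3/CH2Cl2, rt
Reagents that add atoms: Eschenmoser's salt (dimethylmethylideneammonium iodide), C=[N+](C)C.[I-]; iodomethane, CI (methyl group of 3 only)
Why: Kinetic α′-deprotonation of the enone, Mannich reaction with the preformed iminium salt and E1cB loss of trimethylamine from the quaternised base (Mannich α-methylenation) put C20 on C10 as an exocyclic methylene and leave the C5 stereocentre of carvone untouched.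

Step 2
Reactants: 4 (5R)-2-methyl-6-methylidene-5-(prop-1-en-2-yl)cyclohex-2-en-1-one; 5 2-(2-bromoethyl)-2-methyl-1,3-dioxolane
Product: 8 methyl (1R,5R)-2-methyl-6-methylidene-1-[2-(2-methyl-1,3-dioxolan-2-yl)ethyl]-5-(prop-1-en-2-yl)cyclohex-2-en-1-yl carbonate, via Grignard reagent 6 (not isolated), via tertiary alkoxide 7 (not isolated)
Conditions: 5, Mg, THF, rt; anhydrous CeCl3, −78 °C; 4, −78 °C; then ClCO2Me, −78 → 0 °C
Reagents that add atoms: methyl chloroformate, COC(=O)Cl; magnesium, [Mg] (in 6 only)
Why: Cerium-mediated Grignard addition goes 1,2 to the enolisable cross-conjugated ketone, on the face anti to the pseudo-axial isopropenyl group, and the alkoxide is acylated in the same flask to a bis-allylic tertiary carbonate whose C9 configuration is erased in step 3.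

Step 3
Reactants: 8 the tertiary bis-allylic methyl carbonate
Product: 9 2-methyl-2-{2-[(1R,5R)-2-methyl-6-methylidene-5-(prop-1-en-2-yl)cyclohex-2-en-1-yl]ethyl}-1,3-dioxolane (C5 and C9 substituents cis)
Conditions: Pd2(dba)3·CHCl3 (cat.), PBu3, HCO2H, Et3N, THF, rt
Reagents that add atoms: none
Why: In this palladium-catalysed formate hydrogenolysis of an allylic carbonate, zerovalent palladium ionises the carbonate, the allyl unit is held σ at the primary C20, and hydride passes from bound formate to the more substituted terminus C9 on the face anti to the isopropenyl group, which keeps the exocyclic and the C7=C8 alkenes in place and sets C9 with its chain cis to the C5 substituent.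

Step 4
Reactants: 9 the triene ketal
Product: 11 2-{(1R,5R)-4-methyl-6-methylidene-5-[2-(2-methyl-1,3-dioxolan-2-yl)ethyl]cyclohex-3-en-1-yl}propan-1-ol (epimers at C4), via alkylborane 10 (not isolated)
Conditions: 9-BBN (1 equiv), THF, 0 °C → rt; NaOH, H2O2, 0 °C
Reagents that add atoms: 9-BBN, B1C2CCCC1CCC2 (boryl group of 10 only); hydrogen peroxide, OO
Why: In this chemoselective hydroboration–oxidation 9-BBN takes the open isopropenyl group faster than the methylene flanked by two branched ring carbons or the trisubstituted ring alkene, and the C4 epimers are of no consequence because C4 loses its stereogenicity in step 7.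

Step 5
Reactants: 11 the primary alcohol
Product: 12 2-{(1R,5R)-4-methyl-6-methylidene-5-[2-(2-methyl-1,3-dioxolan-2-yl)ethyl]cyclohex-3-en-1-yl}propanal (epimers at C4)
Conditions: Dess–Martin periodinane, CH2Cl2, 0 °C → rt
Reagents that add atoms: none
Why: Dess–Martin oxidation of a primary alcohol under near-neutral conditions leaves the skipped diene and the ketal alone.

Step 6
Reactants: 12 the α-branched aldehyde
Product: 13 3-hydroxy-2-methyl-2-{(1S,5R)-4-methyl-6-methylidene-5-[2-(2-methyl-1,3-dioxolan-2-yl)ethyl]cyclohex-3-en-1-yl}propanal (epimers at C4)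
Conditions: 37% aq. HCHO, K2CO3, MeOH, rt
Reagents that add atoms: formaldehyde, C=O
Why: Crossed aldol with non-enolisable formaldehyde (Tollens-type hydroxymethylation) at the only enolisable position makes C4 quaternary and brings in C19, and its configuration is again irrelevant.

Step 7
Reactants: 13 the β-hydroxy aldehyde
Product: 14 2-methyl-2-{(1S,5R)-4-methyl-6-methylidene-5-[2-(2-methyl-1,3-dioxolan-2-yl)ethyl]cyclohex-3-en-1-yl}propanedial
Conditions: Dess–Martin periodinane, CH2Cl2, 0 °C → rt
Reagents that add atoms: none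
Why: A second Dess–Martin oxidation gives the non-enolisable 2,2-disubstituted malondialdehyde, in which C4 is prochiral and its two formyl groups are diastereotopic.

Step 8
Reactants: 14 the γ,δ-unsaturated dialdehyde; 15 acrolein
Product: 16 (2S,3S,4S,5S,9R,10S)-13,13-ethylenedioxy-2-formyl-3-hydroxy-14,15-dinorlabd-7-en-19-al (trans-decalin; C20 axial, C2-CHO equatorial, C3-OH axial, C4-CHO axial)
Conditions: Fe(acac)3 (cat.), PhSiH2(Oi-Pr), 15 (excess, slow addition), 1,2-dichloroethane, 0 °C → rt; aqueous work-up
Reagents that add atoms: none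
Why: An iron hydride made from Fe(acac)3 and the silane passes a hydrogen atom to the CH2 end of the C10=C20 methylene, the nucleophilic tertiary C10 radical adds to the β-carbon of acrolein (C1–C10 bond), divalent iron reduces the α-formyl radical to an iron enolate, and this enolate adds to one formyl group on C4 (C2–C3 bond). The closest known reaction type is the hydrogen-atom-transfer-initiated radical–polar crossover annulation (Giese addition followed by aldol) of γ,δ-unsaturated aldehydes with enals and enones. Ring A closes by a 6-(enolexo)-exo-trig aldol through a chair that becomes the trans-decalin. At C10 acrolein approaches anti to the two cis, equatorial neighbours (C5 arm and C9 chain), so C1 ends equatorial and C20 axial; at C4 the diastereotopic formyl group reacts that leaves CH3 equatorial and the smaller, flat CHO axial beside axial C20; at C2/C3 the metal-bridged Zimmerman–Traxler-type closure gives the cis aldol, and because an axial C2 formyl group would clash with C20 and C19 this means equatorial CHO and axial OH. The step needs hydrogen-atom transfer to the 1,1-disubstituted alkene ahead of the trisubstituted C7=C8 alkene and of acrolein, which the higher rate for electron-rich terminal methylenes secures, and it needs intermolecular capture of the radical, which the acceptor-free ketal side chain and the excess of acrolein secure. Neither formyl group on C4 can enolise, so the only enolate present is the one created by the crossover.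

Step 9
Reactants: 16 the annulation product
Product: 17 (3S,4S,5S,9R,10S)-13,13-ethylenedioxy-3-hydroxy-14,15-dinorlabd-7-en-19-al
Conditions: RhCl(PPh3)3 (1.1 equiv), toluene, 110 °C
Reagents that add atoms: none
Why: Tsuji–Wilkinson decarbonylation runs by oxidative addition of the formyl C–H bond, CO extrusion and C–H reductive elimination and discriminates by access, so the equatorial secondary C2 formyl group should react while the axial formyl group on quaternary C4 stays.

Step 10
Reactants: 17 the hydroxy aldehyde
Product: 18 (3S,4S,5S,9R,10S)-3-acetoxy-13,13-ethylenedioxy-14,15-dinorlabd-7-en-19-al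
Conditions: Ac2O, DMAP, pyridine, rt → 40 °C
Reagents that add atoms: acetic anhydride, CC(=O)OC(C)=O
Why: DMAP-catalysed acylation of the hindered axial C3 alcohol while C19 is still an aldehyde avoids any competition from a primary alcohol, and the aldehyde cannot enolise or eliminate.

Step 11
Reactants: 18 the acetoxy aldehyde
Product: 20 (3S,4R,5S,9R,10S)-3-acetoxy-19-hydroxy-14,15-dinorlabd-7-en-13-one, via primary alcohol 19 (not isolated)
Conditions: NaBH4, MeOH, 0 °C; then 1 M HCl, THF, rt
Reagents that add atoms: water, O
Why: Borohydride reduces the only aldehyde and the acidic second stage hydrolyses the dioxolane, while acetyl migration is excluded because O3 and C19 are trans-diaxial (antiperiplanar).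

Step 12
Reactants: 20 the methyl ketone; 21 allyl diethylphosphonoacetate
Product: 22 allyl (13E,3S,4R,5S,9R,10S)-3-acetoxy-19-hydroxylabda-7,13-dien-15-oate
Conditions: 21, NaH, THF, 0 °C; 20, rt → 50 °C
Reagents that add atoms: none
Why: Horner–Wadsworth–Emmons olefination of the methyl ketone with a stabilised phosphonate anion should favour the E-trisubstituted enoate, and the minor Z isomer is to be removed by chromatography.

Step 13
Reactants: 22 the allyl ester
Product: 23 (13E,3S,4R,5S,9R,10S)-3-acetoxy-19-hydroxylabda-7,13-dien-15-oic acid (CNP0129162.1)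
Conditions: Pd(PPh3)4 (cat.), morpholine, THF, rt
Reagents that add atoms: none
Why: Zerovalent palladium ionises the allyl ester and morpholine traps the allyl unit (Tsuji–Trost deallylation), which frees the acid under neutral conditions that leave the acetate in place.

Compound list
1 | (S)-(+)-carvone | C=C(C)[C@H]1CC=C(C)C(=O)C1 | starting material
2 | (5S)-6-[(dimethylamino)methyl]-2-methyl-5-(prop-1-en-2-yl)cyclohex-2-en-1-one (Mannich base) | C=C(C)[C@H]1CC=C(C)C(=O)C1CN(C)C | intermediate
3 | methiodide of 2 | C=C(C)[C@H]1CC=C(C)C(=O)C1C[N+](C)(C)C.[I-] | intermediate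
4 | (5R)-2-methyl-6-methylidene-5-(prop-1-en-2-yl)cyclohex-2-en-1-one | C=C(C)[C@H]1CC=C(C)C(=O)C1=C | intermediate
5 | 2-(2-bromoethyl)-2-methyl-1,3-dioxolane | CC1(CCBr)OCCO1 | starting material
6 | [2-(2-methyl-1,3-dioxolan-2-yl)ethyl]magnesium bromide | CC1(CC[Mg]Br)OCCO1 | intermediate
7 | (1R,5R)-2-methyl-6-methylidene-1-[2-(2-methyl-1,3-dioxolan-2-yl)ethyl]-5-(prop-1-en-2-yl)cyclohex-2-en-1-ol (present as its alkoxide) | C=C1[C@@](O)(CCC2(C)OCCO2)C(C)=CC[C@@H]1C(C)=C | intermediate
8 | methyl carbonate of 7 | C=C1[C@@](OC(=O)OC)(CCC2(C)OCCO2)C(C)=CC[C@@H]1C(C)=C | intermediate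
9 | 2-methyl-2-{2-[(1R,5R)-2-methyl-6-methylidene-5-(prop-1-en-2-yl)cyclohex-2-en-1-yl]ethyl}-1,3-dioxolane | C=C1[C@H](CCC2(C)OCCO2)C(C)=CC[C@@H]1C(C)=C | intermediate
10 | B-alkyl-9-BBN adduct of 9 at the isopropenyl group | C=C1[C@H](CCC2(C)OCCO2)C(C)=CC[C@@H]1C(C)CB1C2CCCC1CCC2 | intermediate
11 | 2-{(1R,5R)-4-methyl-6-methylidene-5-[2-(2-methyl-1,3-dioxolan-2-yl)ethyl]cyclohex-3-en-1-yl}propan-1-ol (C4 epimers) | C=C1[C@H](CCC2(C)OCCO2)C(C)=CC[C@@H]1C(C)CO | intermediate
12 | 2-{(1R,5R)-4-methyl-6-methylidene-5-[2-(2-methyl-1,3-dioxolan-2-yl)ethyl]cyclohex-3-en-1-yl}propanal (C4 epimers) | C=C1[C@H](CCC2(C)OCCO2)C(C)=CC[C@@H]1C(C)C=O | intermediate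
13 | 3-hydroxy-2-methyl-2-{(1S,5R)-4-methyl-6-methylidene-5-[2-(2-methyl-1,3-dioxolan-2-yl)ethyl]cyclohex-3-en-1-yl}propanal (C4 epimers) | C=C1[C@H](CCC2(C)OCCO2)C(C)=CC[C@@H]1C(C)(CO)C=O | intermediate
14 | 2-methyl-2-{(1S,5R)-4-methyl-6-methylidene-5-[2-(2-methyl-1,3-dioxolan-2-yl)ethyl]cyclohex-3-en-1-yl}propanedial | C=C1[C@H](CCC2(C)OCCO2)C(C)=CC[C@@H]1C(C)(C=O)C=O | intermediate
15 | acrolein | C=CC=O | starting material
16 | (2S,3S,4S,5S,9R,10S)-13,13-ethylenedioxy-2-formyl-3-hydroxy-14,15-dinorlabd-7-en-19-al | O[C@H]1[C@@H](C=O)C[C@]2(C)[C@H](CC=C(C)[C@H]2CCC3(C)OCCO3)[C@]1(C)C=O | intermediate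
17 | (3S,4S,5S,9R,10S)-13,13-ethylenedioxy-3-hydroxy-14,15-dinorlabd-7-en-19-al | O[C@H]1CC[C@]2(C)[C@H](CC=C(C)[C@H]2CCC3(C)OCCO3)[C@]1(C)C=O | intermediate
18 | (3S,4S,5S,9R,10S)-3-acetoxy-13,13-ethylenedioxy-14,15-dinorlabd-7-en-19-al | CC(=O)O[C@H]1CC[C@]2(C)[C@H](CC=C(C)[C@H]2CCC3(C)OCCO3)[C@]1(C)C=O | intermediate
19 | (3S,4R,5S,9R,10S)-3-acetoxy-13,13-ethylenedioxy-14,15-dinorlabd-7-en-19-ol | CC(=O)O[C@H]1CC[C@]2(C)[C@H](CC=C(C)[C@H]2CCC3(C)OCCO3)[C@]1(C)CO | intermediate
20 | (3S,4R,5S,9R,10S)-3-acetoxy-19-hydroxy-14,15-dinorlabd-7-en-13-one | CC(=O)O[C@H]1CC[C@]2(C)[C@H](CC=C(C)[C@H]2CCC(C)=O)[C@]1(C)CO | intermediate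
21 | allyl diethylphosphonoacetate | C=CCOC(=O)CP(=O)(OCC)OCC | starting material
22 | allyl (13E,3S,4R,5S,9R,10S)-3-acetoxy-19-hydroxylabda-7,13-dien-15-oate | CC(=O)O[C@H]1CC[C@]2(C)[C@H](CC=C(C)[C@H]2CC/C(C)=C/C(=O)OCC=C)[C@]1(C)CO | intermediate
23 | (13E,3S,4R,5S,9R,10S)-3-acetoxy-19-hydroxylabda-7,13-dien-15-oic acid (CNP0129162.1) | CC(=O)O[C@H]1CC[C@]2(C)[C@H](CC=C(C)[C@H]2CC/C(C)=C/C(=O)O)[C@]1(C)CO | target

Total step count: 13. Longest linear sequence: 13 steps (from 1).

Steps most likely to fail

Step 8.
- What may go wrong: the hindered C10 radical may take up a second hydrogen atom. The iron enolate may be protonated or silylated before it reaches a formyl group. Facial selectivity at C10, the choice between the two formyl groups, or the axial placement of the hydroxyl may erode.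
- Fallback (sets out from 14, comes back at 16): the two bond formations are separated. Under protic reductive olefin-coupling conditions (Fe(acac)3, PhSiH3, EtOH, 15) the radical adduct is deliberately protonated to the uncyclised trialdehyde F1. Its new CH2CHO arm is the only enolisable carbonyl, so F1 is then cyclised with Bu2BOTf and i-Pr2NEt at −78 °C, where a closed boron-bridged transition state should enforce the cis aldol 16.

Step 3.
- What may go wrong: hydride may pass to the wrong allyl terminus (C20 or C7), giving conjugated dienes. β-Hydride elimination may give a triene that aromatises. Facial selectivity at C9 may be poor.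
- Fallback (sets out from 7, isolated by aqueous quench of step 2 before the chloroformate is added; comes back at 9): a rhenium-oxo-catalysed 1,3-transposition (O3ReOSiPh3, Et2O, low temperature) moves the hydroxyl group to C20 and gives the conjugated dienyl carbinol F2. A Mitsunobu reaction (PPh3, DEAD) with N-isopropylidene-N′-(2-nitrobenzenesulfonyl)hydrazine gives the protected allylic hydrazine F3. Mild hydrolysis (trifluoroethanol/water) releases the allylic diazene F4. F4 loses nitrogen in a retro-ene step that delivers hydrogen to C9 on the open face and regenerates the exocyclic methylene of 9.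

Step 9.
- What may go wrong: rhodium may insert at the wrong formyl group, the β-hydroxy aldehyde may open by retro-aldol or dehydrate on heating, or the alkylrhodium intermediate may undergo β-elimination.
- Fallback (sets out from 14, comes back at 17): the helper is changed from formyl to ester. The annulation of step 8 is run with methyl acrylate in place of 15 to give the β-hydroxy ester F5. LiOH in aqueous THF gives the hydroxy acid F6, and N-hydroxyphthalimide with diisopropylcarbodiimide gives the redox-active ester F7. Reductive radical decarboxylation (Ru(bpy)3Cl2, Hantzsch ester, blue light) then replaces the carboxyl group by hydrogen to give 17, leaving the C19 aldehyde untouched.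

Further compounds
F1 | step 8 | 2-{(1S,5R,6S)-4,6-dimethyl-5-[2-(2-methyl-1,3-dioxolan-2-yl)ethyl]-6-(3-oxopropyl)cyclohex-3-en-1-yl}-2-methylpropanedial (uncyclised trialdehyde) | O=CCC[C@]1(C)[C@H](CC=C(C)[C@H]1CCC2(C)OCCO2)C(C)(C=O)C=O
F2 | step 3 | {(6R)-3-methyl-2-[2-(2-methyl-1,3-dioxolan-2-yl)ethyl]-6-(prop-1-en-2-yl)cyclohexa-1,3-dien-1-yl}methanol (dienyl carbinol) | OCC1=C(CCC2(C)OCCO2)C(C)=CC[C@@H]1C(C)=C
F3 | step 3 | N-(dienylmethyl)-N-(2-nitrobenzenesulfonyl) acetone hydrazone derived from F2 | CC(C)=NN(CC1=C(CCC2(C)OCCO2)C(C)=CC[C@@H]1C(C)=C)S(=O)(=O)c1ccccc1[N+](=O)[O-]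
F4 | step 3 | allylic diazene derived from F3 | N=NCC1=C(CCC2(C)OCCO2)C(C)=CC[C@@H]1C(C)=C
F5 | step 9 | methyl (2S,3S,4S,5S,9R,10S)-13,13-ethylenedioxy-3-hydroxy-19-oxo-14,15-dinorlabd-7-ene-2-carboxylate | O[C@H]1[C@@H](C(=O)OC)C[C@]2(C)[C@H](CC=C(C)[C@H]2CCC3(C)OCCO3)[C@]1(C)C=O
F6 | step 9 | the corresponding 2-carboxylic acid | O[C@H]1[C@@H](C(=O)O)C[C@]2(C)[C@H](CC=C(C)[C@H]2CCC3(C)OCCO3)[C@]1(C)C=O
F7 | step 9 | N-(acyloxy)phthalimide of F6 | O[C@H]1[C@@H](C(=O)ON3C(=O)c4ccccc4C3=O)C[C@]2(C)[C@H](CC=C(C)[C@H]2CCC5(C)OCCO5)[C@]1(C)C=O
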